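**Retrosynthetic overview**

1. The target comes from a macrocyclic epoxide: the last step opens the C10–C11 epoxide with bromide (C10–Br, C11–OH).
2. Ring B (the 1,4-cyclohexadiene) and the 15-membered lactone are closed together by one light-driven, cobalt-catalysed intramolecular [4+2] of a diene–alkyne ester (bonds Ca–Cf and Cd–Ce; Ca is set here).
3. The ester comes from a Mitsunobu union (inversion at C14) of a C8–C16 hydroxy mesylate enal with 3-(but-2-ynyl)-4-hydroxybenzoic acid (ring A, bought as the 3-formyl acid), then methylenation and epoxide closure.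
4. The C8–C16 chain comes from a Felkin–Anh Grignard addition (C11–C12 bond, sets C11) of a C12–C16 iodide to (R)-5-acetylbutyrolactone.
5. Ketone and iodide both come from one bought lactone acid, whose stereocentre becomes C10 in one half and C14 in the other. Ring order: A bought, then the epoxide, then B and the macrolactone in one step.

Locants: C14 = lactone carbinol carbon (bears the isopropenyl group C15/C16); C13, C12 = CH2; C11 = C(CH3)(OH); C10 = CHBr; C9, C8 = CH2. Ring B: Ca (sp3 CH), Cb (CH3), Cc (H), Cd (H2), Ce (CH3), Cf (bears the ArCH2 group). Ring A = the benzoate.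

Assumption: (R)-5-oxotetrahydrofuran-2-carboxylic acid, the commercial deamination product of D-glutamic acid, is the chiral starting material (if only the amino acid is bought, add one step: NaNO2, aq HCl). Selectivities given are estimates; nothing here has been run.

**Route**

Step 1
Reactants: 1 (R)-5-oxotetrahydrofuran-2-carboxylic acid
Product: 3 (R)-5-acetyldihydrofuran-2(3H)-one, via acid chloride 2 (not isolated)
Conditions: (COCl)2, DMF (cat.), CH2Cl2, 0 → 25 °C; then Me2CuLi, Et2O, −78 °C
Reagents that add atoms: lithium dimethylcuprate (Me2CuLi), [Li+].C[Cu-]C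
Why: Acid chloride formation and Gilman cuprate acylation stop at the methyl ketone at −78 °C and leave the lactone alone; no base is present, so the bought stereocentre (C10 of one half, C14 of the other) is kept.

Step 2
Reactants: 3 (R)-5-acetyldihydrofuran-2(3H)-one
Product: 4 (R)-5-(prop-1-en-2-yl)dihydrofuran-2(3H)-one
Conditions: Zn, CH2Br2, TiCl4, THF–CH2Cl2, 0 → 25 °C
Reagents that add atoms: dibromomethane, BrCBr
Why: Takai–Lombardo methylenation uses a non-basic gem-dimetallic reagent that attacks the ketone but not the lactone, so the adjacent bought centre (future C14) is not epimerised.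

Step 3
Reactants: 4 (R)-5-(prop-1-en-2-yl)dihydrofuran-2(3H)-one
Product: 7 (R)-4-[(tert-butyldimethylsilyl)oxy]-5-methylhex-5-enoic acid, via potassium carboxylate 5 (not isolated), via bis-silyl derivative 6 (not isolated)
Conditions: KOH, MeOH–H2O, 0 °C; evaporate; t-BuMe2SiCl, imidazole, DMF, 25 °C; then AcOH–THF–H2O, 25 °C
Reagents that add atoms: potassium hydroxide (KOH), [K+].[OH-]; tert-butyldimethylsilyl chloride, CC(C)(C)[Si](C)(C)Cl
Why: Lactone saponification, silylation of both oxygens and selective hydrolysis of the labile silyl ester give the O-protected acid without touching the stereocentre.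

Step 4
Reactants: 7 (R)-4-[(tert-butyldimethylsilyl)oxy]-5-methylhex-5-enoic acid
Product: 9 (R)-tert-butyl[(5-iodo-2-methylpent-1-en-3-yl)oxy]dimethylsilane, via Barton ester 8 (not isolated)
Conditions: 2-mercaptopyridine N-oxide, DCC, DMAP (cat.), CH2Cl2, 0 °C, dark; then CHI3, hν (tungsten lamp), PhH, 25 °C
Reagents that add atoms: iodoform, IC(I)I
Why: Barton decarboxylative iodination: visible-light homolysis of the thiohydroxamate ester gives the primary C12 radical, which takes iodine from CHI3 faster than it can attack the distant 1,1-disubstituted alkene; the stereocentre is not involved.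

Step 5
Reactants: 9 (R)-tert-butyl[(5-iodo-2-methylpent-1-en-3-yl)oxy]dimethylsilane; 3 (R)-5-acetyldihydrofuran-2(3H)-one
Product: 11 (R)-5-[(2S,5R)-5-[(tert-butyldimethylsilyl)oxy]-2-hydroxy-6-methylhept-6-en-2-yl]dihydrofuran-2(3H)-one, via Grignard reagent 10 (not isolated)
Conditions: Mg, Et2O, 25 °C; CeCl3, THF, −78 °C; then 3, −78 °C; H2O
Reagents that add atoms: none
Why: Cerium-assisted Grignard 1,2-addition goes to the methyl ketone (not the lactone, and without enolisation) and forms C11–C12; attack anti to the ring C10–O bond (polar Felkin–Anh/Cornforth, the lactone oxygen being a poor chelator) sets C11 as S from the bought C10, expected dr about 5:1 with the minor isomer removed by chromatography.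

Step 6
Reactants: 11 (R)-5-[(2S,5R)-5-[(tert-butyldimethylsilyl)oxy]-2-hydroxy-6-methylhept-6-en-2-yl]dihydrofuran-2(3H)-one
Product: 13 (2E,6R,7S,10R)-10-[(tert-butyldimethylsilyl)oxy]-6,7-dihydroxy-2,7,11-trimethyldodeca-2,11-dienal, via lactol 12 (not isolated)
Conditions: i-Bu2AlH, CH2Cl2, −78 °C; aqueous work-up; then Ph3P=C(CH3)CHO, PhMe, 80 °C
Reagents that add atoms: 2-(triphenylphosphoranylidene)propanal, CC(C=O)=P(c1ccccc1)(c1ccccc1)c1ccccc1
Why: Half-reduction of the lactone to the lactol and Wittig olefination of its open hydroxy-aldehyde form with the formyl-stabilised ylide give the E enal (E preference of stabilised ylides) and free the C10 hydroxyl; no stereocentre is touched.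

Step 7
Reactants: 13 (2E,6R,7S,10R)-10-[(tert-butyldimethylsilyl)oxy]-6,7-dihydroxy-2,7,11-trimethyldodeca-2,11-dienal
Product: 14 (2E,6R,7S,10R)-10-[(tert-butyldimethylsilyl)oxy]-7-hydroxy-2,7,11-trimethyl-1-oxododeca-2,11-dien-6-yl methanesulfonate
Conditions: MsCl, Et3N, CH2Cl2, −20 °C
Reagents that add atoms: methanesulfonyl chloride, CS(=O)(=O)Cl
Why: Sulfonylation discriminates the secondary C10–OH from the tertiary C11–OH and installs the leaving group for the later SN2 epoxide closure.

Step 8
Reactants: 14 (2E,6R,7S,10R)-10-[(tert-butyldimethylsilyl)oxy]-7-hydroxy-2,7,11-trimethyl-1-oxododeca-2,11-dien-6-yl methanesulfonate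
Product: 15 (2E,6R,7S,10R)-7,10-dihydroxy-2,7,11-trimethyl-1-oxododeca-2,11-dien-6-yl methanesulfonate
Conditions: HF·pyridine, pyridine, THF, 0 → 25 °C
Reagents that add atoms: none
Why: Acidic fluoride desilylation frees the C14 hydroxyl while the β-hydroxy mesylate is kept, so that a free C14–OH never sits beside the acid-sensitive C10–C11 epoxide (which would cyclise to a tetrahydrofuran).

Step 9
Reactants: 16 3-formyl-4-hydroxybenzoic acid
Product: 17 4-hydroxy-3-(1-hydroxybut-2-yn-1-yl)benzoic acid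
Conditions: CH3C≡CMgBr (3.5 equiv), THF, 0 → 25 °C; aq HCl
Reagents that add atoms: 1-propynylmagnesium bromide, CC#C[Mg]Br
Why: Grignard 1,2-addition of the alkynyl reagent to the aldehyde after deprotonation of the acid and phenol; the new carbinol centre is racemic and is removed in the next step.

Step 10
Reactants: 17 4-hydroxy-3-(1-hydroxybut-2-yn-1-yl)benzoic acid
Product: 18 3-(but-2-yn-1-yl)-4-hydroxybenzoic acid
Conditions: Et3SiH, CF3CO2H, CH2Cl2, 0 °C
Reagents that add atoms: none
Why: Ionic hydrogenation: acid ionises the benzylic alcohol to an ortho-quinone-methide-type cation (stabilised by the ortho hydroxyl) that Et3SiH reduces at the benzylic carbon.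

Step 11
Reactants: 15 (2E,6R,7S,10R)-7,10-dihydroxy-2,7,11-trimethyl-1-oxododeca-2,11-dien-6-yl methanesulfonate; 18 3-(but-2-yn-1-yl)-4-hydroxybenzoic acid
Product: 19 (2E,6R,7S,10S)-7-hydroxy-6-[(methylsulfonyl)oxy]-2,7,11-trimethyl-1-oxododeca-2,11-dien-10-yl 3-(but-2-yn-1-yl)-4-hydroxybenzoate
Conditions: PPh3, DIAD, THF, 0 → 25 °C
Reagents that add atoms: none
Why: Mitsunobu esterification: the carboxylic acid (far more acidic than the phenol; tertiary C11–OH inert) displaces the activated C14 oxygen by SN2 with inversion, turning the bought R centre into the S-configured ester of the target.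

Step 12
Reactants: 19 (2E,6R,7S,10S)-7-hydroxy-6-[(methylsulfonyl)oxy]-2,7,11-trimethyl-1-oxododeca-2,11-dien-10-yl 3-(but-2-yn-1-yl)-4-hydroxybenzoate
Product: 21 (S)-2-methyl-5-[(2S,3S)-2-methyl-3-[(E)-4-methylhexa-3,5-dien-1-yl]oxiran-2-yl]pent-1-en-3-yl 3-(but-2-yn-1-yl)-4-hydroxybenzoate, via mesyloxy diene 20 (not isolated)
Conditions: Ph3PCH3Br, KN(SiMe3)2, THF, 0 °C; 19, −78 → 0 °C; then K2CO3, MeOH, 0 → 25 °C
Reagents that add atoms: methyltriphenylphosphonium bromide (used as its ylide), C[P+](c1ccccc1)(c1ccccc1)c1ccccc1.[Br-]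
Why: Wittig methylenation of the enal gives the E 1,3-diene (one extra equivalent of ylide is taken up by the phenol), and mild base then lets the C11 alkoxide displace the C10 mesylate (Williamson-type SN2, inversion at C10) to the (10S,11S)-epoxide.

Step 13
Reactants: 21 (S)-2-methyl-5-[(2S,3S)-2-methyl-3-[(E)-4-methylhexa-3,5-dien-1-yl]oxiran-2-yl]pent-1-en-3-yl 3-(but-2-yn-1-yl)-4-hydroxybenzoate
Product: 22 (Ca S,10S,11S,14S)-10,11-epoxy macrolide (the target ring system with the trans-oxirane C10–O–C11 in place of Br and OH)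
Conditions: CoBr2(dppe) (10 mol%), [Ir(ppy)2(dtbbpy)]PF6 (1 mol%), NaB[3,5-(CF3)2C6H3]4 (20 mol%), i-Pr2NEt (20 mol%), ClCH2CH2Cl, slow addition to 1 mM, 450 nm LEDs, 25 °C
Reagents that add atoms: none
Why: Proposed new method: a visible-light-driven cobalt-catalysed macrocyclising [4+2] of an unactivated diene and internal alkyne 13 atoms apart — the photoreduced iridium dye (quenched by i-Pr2NEt) reduces divalent cobalt to a cationic monovalent cobalt–dppe species that binds the s-cis diene and the alkyne, closes a cobaltacycle by oxidative cyclisation and reductively eliminates the 1,4-cyclohexadiene, the tether is relied on to favour the Ca–Cf/Cd–Ce mode, and Ca is set as S under control of the existing centres because only the diene face that keeps the trans-epoxide and the C14 isopropenyl group outside the forming 15-membered ring can reach the alkyne (a model-based prediction); closest known reactions are the zinc-reduced CoBr2(dppe) diene–alkyne Diels–Alder giving 1,4-cyclohexadienes, short-tether metal-catalysed diene–yne [4+2] and photoredox-generated low-valent cobalt in alkyne cycloadditions, and light replaces Zn/ZnI2, which would open the epoxide.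

Step 14
Reactants: 22 (Ca S,10S,11S,14S)-10,11-epoxy macrolide
Product: 23 CNP0186361.2, the (Ca S,10R,11S,14S)-bromohydrin macrolide
Conditions: Li2NiBr4 (LiBr + NiBr2), THF, 0 → 25 °C; aq phosphate buffer
Reagents that add atoms: dilithium tetrabromonickelate (Li2NiBr4), [Li+].[Li+].Br[Ni-2](Br)(Br)Br
Why: Li2NiBr4 delivers soft bromide to the less substituted epoxide carbon C10 by SN2 with inversion (known regiochemistry for trisubstituted epoxides), giving the secondary (R)-bromide and the tertiary (S)-alcohol of the target without touching ester, phenol or the skipped diene.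

**Compound list**

1 | (R)-5-oxotetrahydrofuran-2-carboxylic acid | O=C(O)[C@H]1CCC(=O)O1 | starting material
2 | (R)-5-oxotetrahydrofuran-2-carbonyl chloride | O=C(Cl)[C@H]1CCC(=O)O1 | intermediate
3 | (R)-5-acetyldihydrofuran-2(3H)-one | CC(=O)[C@H]1CCC(=O)O1 | intermediate
4 | (R)-5-(prop-1-en-2-yl)dihydrofuran-2(3H)-one | C=C(C)[C@H]1CCC(=O)O1 | intermediate
5 | potassium (R)-4-hydroxy-5-methylhex-5-enoate | C=C(C)[C@H](O)CCC(=O)[O-].[K+] | intermediate
6 | tert-butyldimethylsilyl (R)-4-[(tert-butyldimethylsilyl)oxy]-5-methylhex-5-enoate | C=C(C)[C@H](O[Si](C)(C)C(C)(C)C)CCC(=O)O[Si](C)(C)C(C)(C)C | intermediate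
7 | (R)-4-[(tert-butyldimethylsilyl)oxy]-5-methylhex-5-enoic acid | C=C(C)[C@H](O[Si](C)(C)C(C)(C)C)CCC(=O)O | intermediate
8 | 2-thioxopyridin-1(2H)-yl (R)-4-[(tert-butyldimethylsilyl)oxy]-5-methylhex-5-enoate | C=C(C)[C@H](O[Si](C)(C)C(C)(C)C)CCC(=O)On1ccccc1=S | intermediate
9 | (R)-tert-butyl[(5-iodo-2-methylpent-1-en-3-yl)oxy]dimethylsilane | C=C(C)[C@H](O[Si](C)(C)C(C)(C)C)CCI | intermediate
10 | [(R)-3-[(tert-butyldimethylsilyl)oxy]-4-methylpent-4-en-1-yl]magnesium iodide | C=C(C)[C@H](O[Si](C)(C)C(C)(C)C)CC[Mg]I | intermediate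
11 | (R)-5-[(2S,5R)-5-[(tert-butyldimethylsilyl)oxy]-2-hydroxy-6-methylhept-6-en-2-yl]dihydrofuran-2(3H)-one | C=C(C)[C@H](O[Si](C)(C)C(C)(C)C)CC[C@](C)(O)[C@H]1CCC(=O)O1 | intermediate
12 | (5R)-5-[(2S,5R)-5-[(tert-butyldimethylsilyl)oxy]-2-hydroxy-6-methylhept-6-en-2-yl]tetrahydrofuran-2-ol (anomer mixture) | C=C(C)[C@H](O[Si](C)(C)C(C)(C)C)CC[C@](C)(O)[C@H]1CCC(O)O1 | intermediate
13 | (2E,6R,7S,10R)-10-[(tert-butyldimethylsilyl)oxy]-6,7-dihydroxy-2,7,11-trimethyldodeca-2,11-dienal | C=C(C)[C@H](O[Si](C)(C)C(C)(C)C)CC[C@](C)(O)[C@H](O)CC/C=C(\C)C=O | intermediate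
14 | (2E,6R,7S,10R)-10-[(tert-butyldimethylsilyl)oxy]-7-hydroxy-2,7,11-trimethyl-1-oxododeca-2,11-dien-6-yl methanesulfonate | C=C(C)[C@H](O[Si](C)(C)C(C)(C)C)CC[C@](C)(O)[C@H](OS(C)(=O)=O)CC/C=C(\C)C=O | intermediate
15 | (2E,6R,7S,10R)-7,10-dihydroxy-2,7,11-trimethyl-1-oxododeca-2,11-dien-6-yl methanesulfonate | C=C(C)[C@H](O)CC[C@](C)(O)[C@H](OS(C)(=O)=O)CC/C=C(\C)C=O | intermediate
16 | 3-formyl-4-hydroxybenzoic acid | O=Cc1cc(ccc1O)C(=O)O | starting material
17 | 4-hydroxy-3-(1-hydroxybut-2-yn-1-yl)benzoic acid (racemic carbinol) | CC#CC(O)c1cc(ccc1O)C(=O)O | intermediate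
18 | 3-(but-2-yn-1-yl)-4-hydroxybenzoic acid | CC#CCc1cc(ccc1O)C(=O)O | intermediate
19 | (2E,6R,7S,10S)-7-hydroxy-6-[(methylsulfonyl)oxy]-2,7,11-trimethyl-1-oxododeca-2,11-dien-10-yl 3-(but-2-yn-1-yl)-4-hydroxybenzoate | C=C(C)[C@@H](OC(=O)c1ccc(O)c(CC#CC)c1)CC[C@](C)(O)[C@H](OS(C)(=O)=O)CC/C=C(\C)C=O | intermediate
20 | (3S,6S,7R,10E)-6-hydroxy-2,6,11-trimethyl-7-[(methylsulfonyl)oxy]trideca-1,10,12-trien-3-yl 3-(but-2-yn-1-yl)-4-hydroxybenzoate | C=C(C)[C@@H](OC(=O)c1ccc(O)c(CC#CC)c1)CC[C@](C)(O)[C@H](OS(C)(=O)=O)CC/C=C(\C)C=C | intermediate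
21 | (S)-2-methyl-5-[(2S,3S)-2-methyl-3-[(E)-4-methylhexa-3,5-dien-1-yl]oxiran-2-yl]pent-1-en-3-yl 3-(but-2-yn-1-yl)-4-hydroxybenzoate | C=C(C)[C@@H](OC(=O)c1ccc(O)c(CC#CC)c1)CC[C@]2(C)O[C@H]2CC/C=C(\C)C=C | intermediate
22 | (Ca S,10S,11S,14S)-10,11-epoxy macrolide: 15-membered lactone of the ring-A acid with C14–O, ring B (2,5-dimethylcyclohexa-1,4-diene) fused at Ca–Cf, trans-oxirane at C10–C11 | C=C(C)[C@@H]1CC[C@]3(C)O[C@H]3CC[C@H]2C(C)=CCC(C)=C2Cc2cc(ccc2O)C(=O)O1 | intermediate
23 | CNP0186361.2, the (Ca S,10R,11S,14S)-bromohydrin macrolide | C=C(C)[C@@H]1CC[C@](C)(O)[C@H](Br)CC[C@H]2C(C)=CCC(C)=C2Cc2cc(ccc2O)C(=O)O1 | target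

**Step count and weak points**

Total: 14 steps. Longest linear sequence: 12 steps (steps 1–8 and 11–14, through 3, 4, 7, 9, 11, 13, 14, 15, 19, 21, 22 to 23). Both halves of the C8–C16 chain come from ketone 3; ring A is made in two steps (9 and 10).

The three steps most likely to fail:

Step 13 (the new cycloaddition) is the largest risk. A 15-membered ring has to close through a cobaltacycle, the tether has to enforce both the Ca–Cf regiochemistry (the alternative Ca–Ce mode would give a 16-membered ring and has no intrinsic penalty) and the diene face, and the monovalent cobalt must leave the epoxide alone. Fallback with known chemistry only, setting out from 15 and 18: methylenate 15 and close the epoxide as in step 12 (Ph3P=CH2; then K2CO3, MeOH) to the epoxy dienol (R)-2-methyl-5-[(2S,3S)-2-methyl-3-[(E)-4-methylhexa-3,5-dien-1-yl]oxiran-2-yl]pent-1-en-3-ol F1. Join F1 and 18 by the known intermolecular cationic-rhodium diene–alkyne [4+2] ([Rh(C8H12)(C10H8)]SbF6, CH2Cl2, 25 °C) to the seco acid F2; here the regio- and Ca-isomers must be separated by HPLC. A Mitsunobu macrolactonisation (PPh3, DIAD added last and slowly, PhMe, 1 mM; inversion at C14) then comes back to the route at 22.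

Step 5 carries the C11 configuration. If the polar Felkin–Anh preference on the lactone ketone is low, or the lactone carbonyl competes, the minor C11 epimer cannot be recycled. Fallback, setting out from 2 and from 9 as its Grignard reagent 10: acylate 10 with 2 (Fe(acac)3 cat., THF, −78 °C) to the ketone (R)-5-[(R)-4-[(tert-butyldimethylsilyl)oxy]-5-methylhex-5-enoyl]dihydrofuran-2(3H)-one F3. Open its activated lactone with Me2NH (THF, 0 °C) to the α-hydroxy ketone amide F4. Add MeMgBr (3.5 equiv, CH2Cl2–Et2O, −78 °C) under Cram-chelate control through the magnesium alkoxide of C10–OH; with the order of the two carbon groups reversed this gives the same (10R,11S) array in the diol amide F5. Relactonisation with PPTS in PhMe at 60 °C (loss of Me2NH) comes back to the route at 11.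

Step 14 is an SN2 at a carbon next to a quaternary centre inside the finished macrocycle, in the presence of an allylic ester and a skipped diene; it may be slow or open at C11. Fallback, setting out from 21: open the epoxide first on the acyclic ester (Li2NiBr4, THF, 25 °C) to the bromohydrin ester (3S,6S,7R,10E)-7-bromo-6-hydroxy-2,6,11-trimethyltrideca-1,10,12-trien-3-yl 3-(but-2-yn-1-yl)-4-hydroxybenzoate F6, and run the step 13 cycloaddition on F6, which comes back to the route directly at 23.

Further compounds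

F1 | step 13 | (R)-2-methyl-5-[(2S,3S)-2-methyl-3-[(E)-4-methylhexa-3,5-dien-1-yl]oxiran-2-yl]pent-1-en-3-ol | C=C(C)[C@H](O)CC[C@]1(C)O[C@H]1CC/C=C(\C)C=C
F2 | step 13 | 3-{[(6S)-6-{2-[(2S,3S)-3-[(3R)-3-hydroxy-4-methylpent-4-en-1-yl]-3-methyloxiran-2-yl]ethyl}-2,5-dimethylcyclohexa-1,4-dien-1-yl]methyl}-4-hydroxybenzoic acid | C=C(C)[C@H](O)CC[C@]1(C)O[C@H]1CC[C@H]1C(C)=CCC(C)=C1Cc1cc(ccc1O)C(=O)O
F3 | step 5 | (R)-5-[(R)-4-[(tert-butyldimethylsilyl)oxy]-5-methylhex-5-enoyl]dihydrofuran-2(3H)-one | C=C(C)[C@H](O[Si](C)(C)C(C)(C)C)CCC(=O)[C@H]1CCC(=O)O1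
F4 | step 5 | (4R,8R)-8-[(tert-butyldimethylsilyl)oxy]-4-hydroxy-N,N,9-trimethyl-5-oxodec-9-enamide | C=C(C)[C@H](O[Si](C)(C)C(C)(C)C)CCC(=O)[C@H](O)CCC(=O)N(C)C
F5 | step 5 | (4R,5S,8R)-8-[(tert-butyldimethylsilyl)oxy]-4,5-dihydroxy-N,N,5,9-tetramethyldec-9-enamide | C=C(C)[C@H](O[Si](C)(C)C(C)(C)C)CC[C@](C)(O)[C@H](O)CCC(=O)N(C)C
F6 | step 14 | (3S,6S,7R,10E)-7-bromo-6-hydroxy-2,6,11-trimethyltrideca-1,10,12-trien-3-yl 3-(but-2-yn-1-yl)-4-hydroxybenzoate | C=C(C)[C@@H](OC(=O)c1ccc(O)c(CC#CC)c1)CC[C@](C)(O)[C@H](Br)CC/C=C(\C)C=C
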